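**Assumption:** Agehoustin C (3'-hydroxy-5,6,7,8,2',4',5'-heptamethoxyflavone) has no stereocentre, so there is no enantiomer to control. Both arenes 1 and 7 are taken as catalogue chemicals.

## Retrosynthetic overview

1. Target 13 ⇐ acetate 12 ⇐ 1,3-diketone 11: ring C is closed last, by forming the O1–C8a aryl C–O bond in a dehydrogenative C–H/O–H coupling onto ring A.
2. 11 ⇐ C-acylation of the ring B methyl ketone 6 with the ring A acid chloride 10.
3. 6 ⇐ phenol 4 (O-acetylation, then Friedel–Crafts acetylation) ⇐ 1,2,4-trimethoxybenzene 1 by lithiation between two OMe groups, borylation and oxidation (this makes the C3'–O bond).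
4. Acid 9 ⇐ 1,2,3,4-tetramethoxybenzene 7 by ortho-lithiation and carboxylation.
5. Ring order: rings A and B are bought as arenes; the pyranone ring C is the only ring formed.

## Route

**Step 1**
Reactants: 1 1,2,4-trimethoxybenzene
Product: 4 2,3,6-trimethoxyphenol, via 2,3,6-trimethoxyphenyllithium 2 (not isolated), via lithium trimethoxy(2,3,6-trimethoxyphenyl)borate 3 (not isolated)
Conditions: n-BuLi (1.1 equiv), THF, 0 °C → rt; B(OMe)3, −78 °C → rt; AcOH, 30% H2O2, 0 °C → rt
Reagents that add atoms: hydrogen peroxide, OO (the phenol oxygen of 4); for the intermediates only: n-butyllithium, [Li]CCCC (Li of 2); trimethyl borate, COB(OC)OC (B(OMe)3 unit of 3)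
Why: Directed ortho-metalation removes the C3–H flanked by two methoxy groups (the most acidic site of 1), and borylation–oxidation (1,2-aryl shift from boron to oxygen) places the hydroxyl on exactly that carbon.

**Step 2**
Reactants: 4 2,3,6-trimethoxyphenol
Product: 6 5-acetyl-2,3,6-trimethoxyphenyl acetate (3'-acetoxy-2',4',5'-trimethoxyacetophenone), via 2,3,6-trimethoxyphenyl acetate 5 (not isolated)
Conditions: Ac2O (4 equiv), Bi(OTf)3 (5 mol%), MeNO2, 0 °C → 45 °C
Reagents that add atoms: acetic anhydride, CC(=O)OC(C)=O (both acetyl groups)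
Why: Fast acid-catalysed O-acetylation is followed by Friedel–Crafts acylation of 5 at C5, which is para to a methoxy group, whereas the only other free position (C4) is para to the poorly donating acetoxy group; excess Ac2O keeps the phenol capped and suppresses Fries chemistry.

**Step 3**
Reactants: 7 1,2,3,4-tetramethoxybenzene
Product: 9 2,3,4,5-tetramethoxybenzoic acid, via 2,3,4,5-tetramethoxyphenyllithium 8 (not isolated)
Conditions: n-BuLi (1.2 equiv), TMEDA, THF, 0 °C; CO2, −78 °C → rt; aq. HCl
Reagents that add atoms: carbon dioxide, O=C=O (the carboxyl group); for the intermediate only: n-butyllithium, [Li]CCCC (Li of 8)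
Why: Methoxy-directed ortho-lithiation of the C2-symmetric arene (its two C–H positions are equivalent) followed by carboxylation of the aryllithium gives a single acid.

**Step 4**
Reactants: 9 2,3,4,5-tetramethoxybenzoic acid; 6 5-acetyl-2,3,6-trimethoxyphenyl acetate
Product: 11 1-(3-acetoxy-2,4,5-trimethoxyphenyl)-3-(2,3,4,5-tetramethoxyphenyl)propane-1,3-dione, via 2,3,4,5-tetramethoxybenzoyl chloride 10 (not isolated)
Conditions: 9, (COCl)2, cat. DMF, CH2Cl2, 0 °C → rt, evaporate; then 6, MgBr2·OEt2 (2.5 equiv), i-Pr2NEt (3 equiv), CH2Cl2, rt; cold aq. citric acid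
Reagents that add atoms: none
Why: Claisen-type C-acylation under soft enolisation: magnesium chelation acidifies the methyl ketone enough for an amine base, the chelated enolate reacts at carbon, and the aryl acetate survives because no strong base or alkoxide is present.

**Step 5**
Reactants: 11 1-(3-acetoxy-2,4,5-trimethoxyphenyl)-3-(2,3,4,5-tetramethoxyphenyl)propane-1,3-dione
Product: 13 Agehoustin C (3'-hydroxy-5,6,7,8,2',4',5'-heptamethoxyflavone), via 3'-acetoxy-5,6,7,8,2',4',5'-heptamethoxyflavone 12 (not isolated)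
Conditions: 9-mesityl-3,6-di-tert-butyl-10-phenylacridinium tetrafluoroborate (5 mol%), Co(dmgH)2(py)Cl (5 mol%), MeCN/HFIP 9:1, 450 nm LEDs, Ar, 25 °C; concentrate; then NH3 (7 M in MeOH), 25 °C
Reagents that add atoms: none
Why: Proposed new method: a cross-dehydrogenative C–H/O–H coupling in which the photoexcited acridinium (about +2.0 V vs SCE) oxidises the more electron-rich tetramethoxyphenyl ring of enolised 11 to its radical cation, the enol oxygen on the carbon bearing ring B adds in a 6-membered closure to the ring A C–H carbon (para to one OMe, ortho to another; the only C–H of ring B is para to the deactivating acetoxy group), and the cobaloxime rearomatises the cyclohexadienyl radical with release of H2, the closest known reaction type being acridinium/cobaloxime dehydrogenative C–H/heteroatom coupling of methoxyarenes through arene radical cations and the photocatalytic dehydrogenative lactonisation of 2-arylbenzoic and Z-cinnamic acids; ammonia then removes the aryl acetate by aminolysis.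

## Compound list

1 | 1,2,4-trimethoxybenzene | COc1ccc(OC)c(OC)c1 | starting material
2 | 2,3,6-trimethoxyphenyllithium | [Li]c1c(OC)c(OC)ccc1OC | intermediate
3 | lithium trimethoxy(2,3,6-trimethoxyphenyl)borate | [Li+].CO[B-](OC)(OC)c1c(OC)c(OC)ccc1OC | intermediate
4 | 2,3,6-trimethoxyphenol | Oc1c(OC)c(OC)ccc1OC | intermediate
5 | 2,3,6-trimethoxyphenyl acetate | CC(=O)Oc1c(OC)c(OC)ccc1OC | intermediate
6 | 5-acetyl-2,3,6-trimethoxyphenyl acetate | CC(=O)Oc1c(OC)c(OC)cc(C(C)=O)c1OC | intermediate
7 | 1,2,3,4-tetramethoxybenzene | COc1ccc(OC)c(OC)c1OC | starting material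
8 | 2,3,4,5-tetramethoxyphenyllithium | [Li]c1cc(OC)c(OC)c(OC)c1OC | intermediate
9 | 2,3,4,5-tetramethoxybenzoic acid | OC(=O)c1cc(OC)c(OC)c(OC)c1OC | intermediate
10 | 2,3,4,5-tetramethoxybenzoyl chloride | O=C(Cl)c1cc(OC)c(OC)c(OC)c1OC | intermediate
11 | 1-(3-acetoxy-2,4,5-trimethoxyphenyl)-3-(2,3,4,5-tetramethoxyphenyl)propane-1,3-dione | CC(=O)Oc1c(OC)c(OC)cc(C(=O)CC(=O)c2cc(OC)c(OC)c(OC)c2OC)c1OC | intermediate
12 | 3'-acetoxy-5,6,7,8,2',4',5'-heptamethoxyflavone | CC(=O)Oc1c(OC)c(OC)cc(-c2cc(=O)c3c(OC)c(OC)c(OC)c(OC)c3o2)c1OC | intermediate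
13 | Agehoustin C, 3'-hydroxy-5,6,7,8,2',4',5'-heptamethoxyflavone (achiral) | COc1cc(-c2cc(=O)c3c(OC)c(OC)c(OC)c(OC)c3o2)c(OC)c(O)c1OC | target

## Step count and risks

Total steps: 5. Longest linear sequence: 4 (steps 1, 2, 4, 5); step 3 is a one-step side branch.

**Step 5 (proposed new step).** Risks: ipso attack of the enol oxygen on the ring A carbon bearing the ortho-OMe (loss of MeOH, giving the 5-demethoxy flavone), oxidation at the central CH of the diketone, or closure onto ring B. Fallback with known chemistry, setting out from 9: bromination with NBS in MeCN at the only free ring position gives 2-bromo-3,4,5,6-tetramethoxybenzoic acid F1. Oxalyl chloride converts it into 2-bromo-3,4,5,6-tetramethoxybenzoyl chloride F2. Acylation of 6 under the conditions of step 4 gives 1-(3-acetoxy-2,4,5-trimethoxyphenyl)-3-(2-bromo-3,4,5,6-tetramethoxyphenyl)propane-1,3-dione F3. A copper-catalysed intramolecular Ullmann-type O-arylation of the enolate (CuI, monovalent copper, 1,10-phenanthroline, K2CO3, DMF, 100 °C) closes ring C regiospecifically at the bromine-bearing carbon. This comes back to the route at 12, which is deacetylated with NH3/MeOH as in step 5.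

**Step 2.** Risks: acid-mediated Fries migration or acetylation of transiently free phenol para to OH (C4), giving the wrong ketone. Fallback, setting out from 4: acetylate with Ac2O/pyridine and isolate 5. Iodinate with NIS and cat. TFA in MeCN to 5-iodo-2,3,6-trimethoxyphenyl acetate F4. Stille coupling with tributyl(1-ethoxyvinyl)stannane (PdCl2(PPh3)2, toluene, 100 °C) gives 5-(1-ethoxyvinyl)-2,3,6-trimethoxyphenyl acetate F5, and dilute aqueous HCl hydrolyses the enol ether. This halogenation/cross-coupling sequence has no acylium or Fries manifold and comes back at 6.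

**Step 4.** Risks: O-acylation or double acylation, slow reaction of the ortho-substituted acid chloride, and acetyl transfer from the aryl acetate. Fallback (aldol addition then oxidation instead of acylation), setting out from 7 and 6: lithiate 7 as in step 3 to 8 and quench with DMF to give 2,3,4,5-tetramethoxybenzaldehyde F6. Convert 6 with TMSOTf/Et3N into 2,3,6-trimethoxy-5-[1-(trimethylsilyloxy)vinyl]phenyl acetate F7. A Mukaiyama aldol addition (BF3·OEt2, CH2Cl2, −78 °C) gives racemic 1-(3-acetoxy-2,4,5-trimethoxyphenyl)-3-hydroxy-3-(2,3,4,5-tetramethoxyphenyl)propan-1-one F8. Dess–Martin oxidation of the carbinol removes the stereocentre and comes back at 11.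

## Further compounds

F1 | step 5 | 2-bromo-3,4,5,6-tetramethoxybenzoic acid | OC(=O)c1c(Br)c(OC)c(OC)c(OC)c1OC
F2 | step 5 | 2-bromo-3,4,5,6-tetramethoxybenzoyl chloride | O=C(Cl)c1c(Br)c(OC)c(OC)c(OC)c1OC
F3 | step 5 | 1-(3-acetoxy-2,4,5-trimethoxyphenyl)-3-(2-bromo-3,4,5,6-tetramethoxyphenyl)propane-1,3-dione | CC(=O)Oc1c(OC)c(OC)cc(C(=O)CC(=O)c2c(Br)c(OC)c(OC)c(OC)c2OC)c1OC
F4 | step 2 | 5-iodo-2,3,6-trimethoxyphenyl acetate | CC(=O)Oc1c(OC)c(OC)cc(I)c1OC
F5 | step 2 | 5-(1-ethoxyvinyl)-2,3,6-trimethoxyphenyl acetate | CC(=O)Oc1c(OC)c(OC)cc(C(=C)OCC)c1OC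
F6 | step 4 | 2,3,4,5-tetramethoxybenzaldehyde | O=Cc1cc(OC)c(OC)c(OC)c1OC
F7 | step 4 | 2,3,6-trimethoxy-5-[1-(trimethylsilyloxy)vinyl]phenyl acetate | CC(=O)Oc1c(OC)c(OC)cc(C(=C)O[Si](C)(C)C)c1OC
F8 | step 4 | racemic 1-(3-acetoxy-2,4,5-trimethoxyphenyl)-3-hydroxy-3-(2,3,4,5-tetramethoxyphenyl)propan-1-one | CC(=O)Oc1c(OC)c(OC)cc(C(=O)CC(O)c2cc(OC)c(OC)c(OC)c2OC)c1OC
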